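## Analysis of the target

Target 22 is a C2-symmetric biphenyl with no ring other than the two benzene rings and no stereocentre. The ring assembled through the aryne is called ring B (atoms C1–C6) and the other ring A (atoms C1'–C6'); chain carbons are C7–C9 and C7'–C9', counted from the ring. Each ring carries, in the same order, the biaryl bond at C1, a free hydroxyl at C2, a methoxy group at C3 and a 2-carboxyethyl chain at C5, para to the hydroxyl. The four positions ortho to the axis hold only OH and H, so the axis rotates freely and no configuration has to be controlled. The sensitive groups are the two electron-rich guaiacol-type phenols, which are easily oxidised and halogenated, and the two carboxylic acids, which cannot pass through organometallic steps. The difficulty is one of regiochemistry and timing: three contiguous substituents (aryl, OH, OMe) must be placed on a tetrasubstituted ring, with the biaryl bond ortho to oxygen on both sides. The strategy rests on the C1(aryl)–C2(OH)–C3(OMe) triad of ring B. This is the pattern obtained when a carbon nucleophile and then an oxygen electrophile are added across the C1–C2 triple bond of a 3-methoxybenzyne, with the C3 methoxy group deciding where each goes.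

## Retrosynthetic reasoning

**Disconnection 1 (22 ⇒ 21).** The last bonds cut are the two O–CH2 acetal bonds of bis(methoxymethyl) ether 21. Both phenols stay masked until every oxidising reagent has been used. The forward step is a plain acetal hydrolysis that touches neither the acids nor the rings.

**Disconnection 2 (21 ⇒ 19 ⇒ 18).** The carboxyl carbons C9 and C9' are traced back to the primary alcohols of diol 19 and these to the silyl ethers of 18. No C–C bond is cut. A carboxylic acid or ester could not survive the aryl-metal chemistry that builds the biaryl, whereas a silyl-protected primary alcohol can. The forward oxidation must take two CH2OH groups to CO2H without attacking two electron-rich arenes, which is why both phenols are capped at this stage.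

**Disconnection 3 (18 ⇒ 17).** The C2–O–CH2 bond is cut to give phenol 17. Capping makes the two rings identical again and is needed only because a free guaiacol-type phenol would not survive the chain oxidation.

**Disconnection 4, key (17 ⇒ 7 + 12).** In ring B the C1–C1' bond and the C2–O bond are cut in one operation. This leads to aryne 14 as acceptor, Grignard reagent 7 as carbon nucleophile and an electrophilic oxygen source. Cutting the biaryl bond alone would require two halves that each already carry oxygen next to a halogen or metal. The aryne route lets ring B start as fluoroarene 12, where fluorine marks C1, the most acidic proton sits on C2 and the C3 methoxy group steers both new bonds. The forward reaction must metalate 12 at C2 (13), release 14, add 7 at C1 only, and turn the C2–metal bond of 15 through boronate 16 into the hydroxyl group.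

**Disconnection 5 (12 ⇒ 10 + 9; 9 ⇒ 8).** The C5–C7 bond between ring B and its chain is cut. Aryl bromide 10 is a commercial arene with exactly the 1,3,5-pattern of fluorine, methoxy and coupling handle. The three-carbon chain comes from allyl silyl ether 9, made from allyl alcohol 8. The forward step is an alkyl–aryl cross-coupling through alkylborane 11 that must leave the C–F bond alone.

**Disconnection 6 (7 ⇒ 5 ⇒ 4 ⇒ 2 ⇒ 1).** The C1'–Mg bond of 7 is traced through aryllithium 6 to the C1'–H bond of arene 5. The acetal on the C2' oxygen serves both as protecting group and as director of metalation to C1', so no halogenation step is needed. Arene 5 comes from eugenol 1, which already contains ring A with oxygen at C2', methoxy at C3' and all three chain carbons at C5'. Only protection (2), anti-Markovnikov hydration of the allyl group (through 3 to 4) and silylation are required.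

## Alternatives that were turned down

**Alternative 1:** Ring B itself is opened at C1–C2 and C5–C6. C1 and C6 come from an ethynyl group on ring A, and C2–C5 from a 2-pyrone that already carries the C3 methoxy group and the C5 chain. The two phenolic oxygens are joined through a diisopropylsilylene bridge in precursor A2.
- Forward key step: heating A2 should bring about an intramolecular [4+2] cycloaddition of the pyrone diene to the alkyne. Cycloreversion of the bridged lactone then aromatises ring B and leaves the seven-membered dioxasilepine A1. Desilylation and ester hydrolysis would finish.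
- In its favour: the tether fixes the orientation of the addends, so the substitution pattern of ring B is not a selectivity question. Both phenols emerge masked by a single group. The chains travel at the acid oxidation level, so no late oxidation is needed. On these three points it is stronger than the chosen route.
- Against: A2 needs a fully substituted 3-hydroxy-2-pyrone, an ortho-ethynylphenol derived from ring A, and a mixed bis(oxy)silane between two different hindered hydroxyl partners. That silane forms alongside the symmetric products and is moisture-sensitive. The cycloaddition pairs an electron-rich dioxygenated pyrone with an unactivated terminal aryl alkyne through a medium-sized tether, so it needs forcing temperatures at which the Si–O bonds may not hold.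
- Comparison: the chosen route takes both rings as intact arenes (1 and 10) with every oxygen already in place and forms the biaryl in one flask by a reaction type with close analogy. It is shorter by several steps and concentrates the uncertainty in one step instead of spreading it over tether formation and cycloaddition.

**Alternative 2:** Ring B is cut at C1–C6 and C3–C4. C1–C2–C3 come from the ring-A-substituted methoxyacetone A4, whose carbonyl carbon becomes the phenol carbon C2. C4–C5–C6 come from the chain-bearing malondialdehyde A5.
- Forward key step: base-mediated double aldol condensation of A4 with A5, dehydration and tautomerisation should give phenol A3. Debenzylation and saponification would follow.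
- In its favour: the step is convergent, builds ring B with every substituent placed by constitution, delivers the C2 hydroxyl free, and keeps the chains as esters. It is at least as strong as the chosen route on regiochemical certainty.
- Against: A5 is a labile 2-alkylmalondialdehyde that exists as an enol and becomes a poor electrophile once deprotonated. Double condensations of this kind work well mainly with strongly activated partners, not with a simple dialkyl-type ketone. A4 can self-condense and has two different enolisable sites. Both methyl esters are exposed to base. A4 itself requires a benzylic ketone on a ring A that already carries three substituents, which costs several steps.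
- Comparison: the step count is no better than that of the chosen route, and the weakest precedent sits exactly at the ring-forming step. The chosen key step has close precedent and uses partners made in two to four routine steps.

**Alternative 3:** Both chains are cut at C7=C8 and C7'=C8' of the unsaturated diacid A6, leading back to dialdehyde A7. A7 is available in one oxidative coupling from vanillin A8.
- Forward key step: two-fold Knoevenagel–Doebner condensation of A7 with malonic acid A9 and decarboxylation should give A6. Hydrogenation of both alkenes then gives 22.
- In its favour: three steps from A8, no protecting groups, cheap materials. The ortho–ortho phenol coupling is regiochemically unambiguous because the para position is blocked. For 22 itself this alternative is clearly stronger than the chosen strategy on step economy and cost.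
- Against: A7 is very poorly soluble, and one-electron phenol coupling brings over-oxidation and oligomer formation. Para-hydroxycinnamic acids such as A6 can lose a second carboxyl group to vinylphenols on prolonged heating under the condensation conditions.
- Comparison: the chosen strategy is longer but does not depend on the symmetry of the target. Rings A and B enter as separate building blocks (7 and 12) and leave the key step chemically differentiated, since 17 has one free and one protected phenol. The same sequence can therefore serve unsymmetrical or singly labelled congeners and mono-O-alkylated derivatives. All its intermediates are soluble, lipophilic and chromatographable.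

Key step: step 7

Remark on the chemistry: the four positions ortho to the biaryl bond carry only OH and H, so the axis is taken as freely rotating and no axial configuration is assigned.

## Route

**Step 1**
Reactants: 1 eugenol (4-allyl-2-methoxyphenol)
Product: 2 4-allyl-2-methoxy-1-(methoxymethoxy)benzene
Conditions: MOMCl, i-Pr2NEt, CH2Cl2, 0 °C → rt
Reagents that add atoms: chloromethyl methyl ether (MOMCl), COCCl
Why: Williamson-type O-alkylation of the phenol with a reactive α-chloro ether under amine base; the acetal protects the phenol and later directs the ortho-metalation.

**Step 2**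
Reactants: 2 4-allyl-2-methoxy-1-(methoxymethoxy)benzene
Product: 4 3-[3-methoxy-4-(methoxymethoxy)phenyl]propan-1-ol, via alkylborane 3 (not isolated)
Conditions: 9-BBN, THF, 0 °C → rt; then NaOH aq, 30% H2O2, 0 °C → rt
Reagents that add atoms: hydrogen peroxide, OO (alcohol oxygen); 9-borabicyclo[3.3.1]nonane (9-BBN), [H]B1C2CCCC1CCC2 (boron carried only in intermediate 3)
Why: Hydroboration–oxidation; the bulky dialkylborane places boron on the terminal carbon of the allyl group (anti-Markovnikov) and alkaline peroxide replaces boron by hydroxyl, while the acetal is stable to both stages.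

**Step 3**
Reactants: 4 3-[3-methoxy-4-(methoxymethoxy)phenyl]propan-1-ol
Product: 5 triisopropyl{3-[3-methoxy-4-(methoxymethoxy)phenyl]propoxy}silane
Conditions: TIPSCl, imidazole, DMF, rt
Reagents that add atoms: chlorotriisopropylsilane (TIPSCl), CC(C)[Si](Cl)(C(C)C)C(C)C
Why: Silyl ether formation on a primary alcohol; the triisopropylsilyl ether tolerates alkyllithium and Grignard reagents, aqueous base and alkaline peroxide in the following steps.

**Step 4**
Reactants: 5 triisopropyl{3-[3-methoxy-4-(methoxymethoxy)phenyl]propoxy}silane
Product: 7 {3-methoxy-2-(methoxymethoxy)-5-[3-(triisopropylsilyloxy)propyl]phenyl}magnesium bromide, via aryllithium 6 (not isolated)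
Conditions: n-BuLi (0.95 equiv), TMEDA, THF, 0 °C; then MgBr2·OEt2, 0 °C → rt; THF solution used directly
Reagents that add atoms: magnesium bromide (as its diethyl etherate), Br[Mg]Br; n-butyllithium, [Li]CCCC (lithium carried only in intermediate 6)
Why: Directed ortho-metalation followed by lithium-to-magnesium transmetalation; the methoxymethoxy group is the stronger director and its only ortho hydrogen (C1') is unhindered, whereas the site next to the methoxy group is flanked by the chain. A slight deficit of n-BuLi keeps free alkyl metal out of the aryne step.

**Step 5**
Reactants: 8 allyl alcohol (prop-2-en-1-ol)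
Product: 9 allyloxytriisopropylsilane
Conditions: TIPSCl, imidazole, CH2Cl2, 0 °C → rt
Reagents that add atoms: chlorotriisopropylsilane (TIPSCl), CC(C)[Si](Cl)(C(C)C)C(C)C
Why: Silyl ether formation on a primary allylic alcohol; the product supplies the three chain carbons of ring B in protected form.

**Step 6**
Reactants: 9 allyloxytriisopropylsilane; 10 1-bromo-3-fluoro-5-methoxybenzene
Product: 12 [3-(3-fluoro-5-methoxyphenyl)propoxy]triisopropylsilane, via alkylborane 11 (not isolated)
Conditions: 9 (1.3 equiv), 9-BBN, THF, rt; then 10, Pd(dppf)Cl2 (3 mol %), K3PO4 aq, DMF, 60 °C
Reagents that add atoms: 9-borabicyclo[3.3.1]nonane (9-BBN), [H]B1C2CCCC1CCC2 (boron carried only in intermediate 11)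
Why: B-alkyl Suzuki–Miyaura coupling; 9-BBN adds anti-Markovnikov to the terminal alkene of 9 and the primary alkyl group is transferred to the arylpalladium bromide formed from 10, while the C–F bond does not undergo oxidative addition to zerovalent palladium under these conditions.

**Step 7**
Reactants: 12 [3-(3-fluoro-5-methoxyphenyl)propoxy]triisopropylsilane; 7 {3-methoxy-2-(methoxymethoxy)-5-[3-(triisopropylsilyloxy)propyl]phenyl}magnesium bromide
Product: 17 3,3'-dimethoxy-2'-(methoxymethoxy)-5,5'-bis[3-(triisopropylsilyloxy)propyl]biphenyl-2-ol, via lithiated fluoroarene 13 (not isolated), via aryne 14 (not isolated), via biarylmagnesium bromide 15 (not isolated), via dimethyl boronate 16 (not isolated)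
Conditions: 12, n-BuLi (1.0 equiv), THF, −78 °C; add 7 (1.3 equiv) in THF, −78 °C → rt; B(OMe)3, 0 °C → rt; then NaOH aq, 30% H2O2, 0 °C
Reagents that add atoms: hydrogen peroxide, OO (phenol oxygen); n-butyllithium, [Li]CCCC (lithium carried only in intermediate 13); trimethyl borate, COB(OC)OC (boron and methoxy groups carried only in intermediate 16)
Why: n-BuLi removes the C2 proton of 12, the one flanked by fluorine and methoxy and by far the most acidic, to give aryllithium 13, which is stable at −78 °C. With Grignard reagent 7 already present, warming lets 13 lose LiF to aryne 14 (triple bond C1–C2, methoxy on C3), so the aryne is generated in an excess of the intended nucleophile. The aryl group of 7 adds at C1, the aryne carbon remote from the methoxy group, because the σ-withdrawing oxygen polarises and distorts the aryne so that negative charge builds at C2, where it is stabilised inductively and by O–Mg coordination, and because C1 is the less hindered terminus; this forms the C1–C1' bond and arylmagnesium 15. Intermediate 15 is flanked by an aryl and a methoxy group and is therefore a much poorer nucleophile towards further aryne than 7, which limits oligomerisation. B(OMe)3 converts the C2–Mg bond into boronate 16, and alkaline H2O2 effects the 1,2-shift of the aryl group from boron to oxygen, which forms the C2–O bond at exactly the metalated carbon. The closest known reaction type is the addition of aryl Grignard reagents to 3-methoxybenzynes generated from ortho-lithiated 3-fluoroanisoles with electrophilic quench of the resulting 2-biarylmagnesium halide, combined with the standard borylation–oxidation of aryl Grignard reagents to phenols. No ring closes and no stereocentre is formed; the selectivities needed are the site of lithiation, the regiochemistry of aryne addition and the preference of 14 for 7 over 13 and 15, secured respectively by the F/OMe-flanked proton, the C3 methoxy group, and the stoichiometry and steric difference of the nucleophiles.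

**Step 8**
Reactants: 17 3,3'-dimethoxy-2'-(methoxymethoxy)-5,5'-bis[3-(triisopropylsilyloxy)propyl]biphenyl-2-ol
Product: 18 3,3'-dimethoxy-2,2'-bis(methoxymethoxy)-5,5'-bis[3-(triisopropylsilyloxy)propyl]biphenyl
Conditions: NaH, MOMCl, THF/DMF, 0 °C → rt
Reagents that add atoms: chloromethyl methyl ether (MOMCl), COCCl
Why: Williamson-type O-alkylation of the sodium phenoxide; the small, reactive electrophile reaches the oxygen flanked by aryl and methoxy groups, and the product is C2-symmetric.

**Step 9**
Reactants: 18 3,3'-dimethoxy-2,2'-bis(methoxymethoxy)-5,5'-bis[3-(triisopropylsilyloxy)propyl]biphenyl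
Product: 19 3,3'-[5,5'-dimethoxy-6,6'-bis(methoxymethoxy)biphenyl-3,3'-diyl]di(propan-1-ol)
Conditions: TBAF, THF, rt → 40 °C
Reagents that add atoms: none
Why: Fluoride-mediated desilylation driven by the strong Si–F bond; aryl methoxymethyl ethers and methyl ethers are inert to TBAF.

**Step 10**
Reactants: 19 3,3'-[5,5'-dimethoxy-6,6'-bis(methoxymethoxy)biphenyl-3,3'-diyl]di(propan-1-ol)
Product: 21 3,3'-[5,5'-dimethoxy-6,6'-bis(methoxymethoxy)biphenyl-3,3'-diyl]dipropanoic acid, via dialdehyde 20 (not isolated)
Conditions: TEMPO (cat.), NaOCl (cat.), NaClO2, MeCN/phosphate buffer pH 6.7, 35 °C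
Reagents that add atoms: sodium chlorite, [Na+].[O-]Cl=O (carboxyl oxygen)
Why: TEMPO-catalysed alcohol oxidation with NaClO2 as terminal oxidant; the oxoammonium ion takes each primary alcohol to the aldehyde, which chlorite converts into the acid while regenerating hypochlorite. With only catalytic hypochlorite near neutral pH, chlorination of the electron-rich rings should be suppressed and the acetals should survive.

**Step 11**
Reactants: 21 3,3'-[5,5'-dimethoxy-6,6'-bis(methoxymethoxy)biphenyl-3,3'-diyl]dipropanoic acid
Product: 22 3,3'-(6,6'-dihydroxy-5,5'-dimethoxybiphenyl-3,3'-diyl)dipropanoic acid (CNP0122720.0)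
Conditions: 3 M HCl aq, THF, 50 °C
Reagents that add atoms: none
Why: Acid-catalysed hydrolysis of the two aryl methoxymethyl acetals; an alcohol-free aqueous medium avoids Fischer esterification of the acids, and the positions ortho and para to each liberated phenol are substituted, which limits recapture of formaldehyde.

## Compound list

1 | eugenol (4-allyl-2-methoxyphenol) | C=CCc1ccc(O)c(OC)c1 | starting material
2 | 4-allyl-2-methoxy-1-(methoxymethoxy)benzene | C=CCc1ccc(OCOC)c(OC)c1 | intermediate
3 | 9-{3-[3-methoxy-4-(methoxymethoxy)phenyl]propyl}-9-borabicyclo[3.3.1]nonane (not isolated) | COCOc1ccc(CCCB2C3CCCC2CCC3)cc1OC | intermediate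
4 | 3-[3-methoxy-4-(methoxymethoxy)phenyl]propan-1-ol | COCOc1ccc(CCCO)cc1OC | intermediate
5 | triisopropyl{3-[3-methoxy-4-(methoxymethoxy)phenyl]propoxy}silane | COCOc1ccc(CCCO[Si](C(C)C)(C(C)C)C(C)C)cc1OC | intermediate
6 | {3-methoxy-2-(methoxymethoxy)-5-[3-(triisopropylsilyloxy)propyl]phenyl}lithium (not isolated) | COCOc1c(OC)cc(CCCO[Si](C(C)C)(C(C)C)C(C)C)cc1[Li] | intermediate
7 | {3-methoxy-2-(methoxymethoxy)-5-[3-(triisopropylsilyloxy)propyl]phenyl}magnesium bromide (used as THF solution) | COCOc1c(OC)cc(CCCO[Si](C(C)C)(C(C)C)C(C)C)cc1[Mg]Br | intermediate
8 | allyl alcohol (prop-2-en-1-ol) | C=CCO | starting material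
9 | allyloxytriisopropylsilane | C=CCO[Si](C(C)C)(C(C)C)C(C)C | intermediate
10 | 1-bromo-3-fluoro-5-methoxybenzene | COc1cc(F)cc(Br)c1 | starting material
11 | 9-[3-(triisopropylsilyloxy)propyl]-9-borabicyclo[3.3.1]nonane (not isolated) | CC(C)[Si](OCCCB1C2CCCC1CCC2)(C(C)C)C(C)C | intermediate
12 | [3-(3-fluoro-5-methoxyphenyl)propoxy]triisopropylsilane | COc1cc(F)cc(CCCO[Si](C(C)C)(C(C)C)C(C)C)c1 | intermediate
13 | {2-fluoro-6-methoxy-4-[3-(triisopropylsilyloxy)propyl]phenyl}lithium (not isolated) | COc1cc(CCCO[Si](C(C)C)(C(C)C)C(C)C)cc(F)c1[Li] | intermediate
14 | 3-methoxy-5-[3-(triisopropylsilyloxy)propyl]benzyne (1,2-didehydrobenzene; not isolated) | COC1=CC(CCCO[Si](C(C)C)(C(C)C)C(C)C)=CC#C1 | intermediate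
15 | {3,3'-dimethoxy-2'-(methoxymethoxy)-5,5'-bis[3-(triisopropylsilyloxy)propyl]biphenyl-2-yl}magnesium bromide (not isolated) | COCOc1c(OC)cc(CCCO[Si](C(C)C)(C(C)C)C(C)C)cc1-c1cc(CCCO[Si](C(C)C)(C(C)C)C(C)C)cc(OC)c1[Mg]Br | intermediate
16 | dimethyl {3,3'-dimethoxy-2'-(methoxymethoxy)-5,5'-bis[3-(triisopropylsilyloxy)propyl]biphenyl-2-yl}boronate (not isolated) | COCOc1c(OC)cc(CCCO[Si](C(C)C)(C(C)C)C(C)C)cc1-c1cc(CCCO[Si](C(C)C)(C(C)C)C(C)C)cc(OC)c1B(OC)OC | intermediate
17 | 3,3'-dimethoxy-2'-(methoxymethoxy)-5,5'-bis[3-(triisopropylsilyloxy)propyl]biphenyl-2-ol | COCOc1c(OC)cc(CCCO[Si](C(C)C)(C(C)C)C(C)C)cc1-c1cc(CCCO[Si](C(C)C)(C(C)C)C(C)C)cc(OC)c1O | intermediate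
18 | 3,3'-dimethoxy-2,2'-bis(methoxymethoxy)-5,5'-bis[3-(triisopropylsilyloxy)propyl]biphenyl | COCOc1c(OC)cc(CCCO[Si](C(C)C)(C(C)C)C(C)C)cc1-c1cc(CCCO[Si](C(C)C)(C(C)C)C(C)C)cc(OC)c1OCOC | intermediate
19 | 3,3'-[5,5'-dimethoxy-6,6'-bis(methoxymethoxy)biphenyl-3,3'-diyl]di(propan-1-ol) | COCOc1c(OC)cc(CCCO)cc1-c1cc(CCCO)cc(OC)c1OCOC | intermediate
20 | 3,3'-[5,5'-dimethoxy-6,6'-bis(methoxymethoxy)biphenyl-3,3'-diyl]dipropanal (not isolated) | COCOc1c(OC)cc(CCC=O)cc1-c1cc(CCC=O)cc(OC)c1OCOC | intermediate
21 | 3,3'-[5,5'-dimethoxy-6,6'-bis(methoxymethoxy)biphenyl-3,3'-diyl]dipropanoic acid | COCOc1c(OC)cc(CCC(=O)O)cc1-c1cc(CCC(=O)O)cc(OC)c1OCOC | intermediate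
22 | 3,3'-(6,6'-dihydroxy-5,5'-dimethoxybiphenyl-3,3'-diyl)dipropanoic acid (CNP0122720.0) | COc1cc(CCC(=O)O)cc(-c2cc(CCC(=O)O)cc(OC)c2O)c1O | target

## Step count and risk

Total step count: 11. Longest linear sequence: 9 steps (steps 1–4 and 7–11, from eugenol 1); steps 5 and 6 form the two-step branch to 12.

**Step 7 (key step).** The aryne may not be intercepted cleanly by 7. Lithiated 13 or the product organomagnesium 15 can add to 14 in competition, which leads to oligomer formation. The hindered C2–Mg bond of 15 may also be borylated too slowly, so that protonation on work-up replaces the wanted oxygenation. Surplus 7 is borylated and oxidised as well, which complicates the separation of phenols. Fallback: the symmetry of the target is used instead of the aryne. Setting out from Grignard reagent 7, oxidative homocoupling (FeCl3 cat., 1,2-dichloroethane as stoichiometric oxidant, THF, rt) should join two C1' carbons and give bis(methoxymethyl) ether 18 directly. The route is rejoined at 18, before step 9; no compound outside the list is formed (F0).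

**Step 4.** Metalation may be incomplete or partly mis-sited, and unreacted butyllithium carried into step 7 would compete for the aryne; the titre of the reagent solution is then uncertain. Fallback: the metal is placed by halogenation instead of deprotonation. Setting out from eugenol 1:
- Hydroboration–oxidation with the phenol free (9-BBN, 2.2 equiv, then NaOH/H2O2) should give 4-(3-hydroxypropyl)-2-methoxyphenol F1.
- Electrophilic bromination ortho to the free hydroxyl (NBS, MeCN, 0 °C; the para position is blocked) should give 2-bromo-4-(3-hydroxypropyl)-6-methoxyphenol F2.
- Phenoxide-selective alkylation (MOMCl, K2CO3, acetone) should give 3-[3-bromo-5-methoxy-4-(methoxymethoxy)phenyl]propan-1-ol F3.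
- Silylation (TIPSCl, imidazole) should give {3-[3-bromo-5-methoxy-4-(methoxymethoxy)phenyl]propoxy}triisopropylsilane F4.
- Magnesium insertion (Mg turnings, LiCl, THF) converts F4 into Grignard reagent 7, free of alkyllithium, where the route is rejoined.

**Step 10.** Hypochlorite-derived electrophilic chlorine may attack the electron-rich rings, the oxidation may stall at the aldehyde stage, and a drift to acidic pH would start to cleave the acetals. Fallback: the nitroxyl/hypochlorite manifold is replaced by a two-stage sequence. Setting out from diol 19, Dess–Martin oxidation (NaHCO3-buffered CH2Cl2) gives dialdehyde 20, which is isolated. Pinnick oxidation (NaClO2, NaH2PO4, 2-methyl-2-butene as hypochlorite scavenger, t-BuOH/H2O) then returns to diacid 21. No compound outside the list is formed (F0).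

**Step 6.** Alkyl transfer from boron to palladium may be slow, so that protodeboronation of 11 or β-hydride elimination from the alkylpalladium intermediate and reduction of the aryl halide take over. Fallback: the chain is attached through an sp carbon. Setting out from aryl bromide 10, Sonogashira coupling with commercial triisopropyl(prop-2-ynyloxy)silane (Pd(PPh3)2Cl2, CuI, Et3N, 50 °C) should give {[3-(3-fluoro-5-methoxyphenyl)prop-2-yn-1-yl]oxy}triisopropylsilane F5. Hydrogenation of the triple bond (H2, Pd/C, EtOAc) then returns to fluoroarene 12; the aryl fluoride and the silyl ether are stable to these conditions.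

**Step 11.** Formaldehyde released in acid may recombine with the electron-rich rings at C6 and C6' (para to the methoxy groups), and hydrolysis of the hindered acetals may be incomplete. Fallback: the acetals are removed by transacetalisation and the acids are freed in a separate step. Setting out from 21, HCl in MeOH (rt → 40 °C) transfers the methylene units to the solvent and at the same time esterifies both acids, giving dimethyl 3,3'-(6,6'-dihydroxy-5,5'-dimethoxybiphenyl-3,3'-diyl)dipropanoate F6. Saponification (LiOH, THF/H2O, under argon, then acidification) returns to target 22.

## Further compounds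

F0 | step 7 | none | none
F1 | step 4 | 4-(3-hydroxypropyl)-2-methoxyphenol | COc1cc(CCCO)ccc1O
F2 | step 4 | 2-bromo-4-(3-hydroxypropyl)-6-methoxyphenol | COc1cc(CCCO)cc(Br)c1O
F3 | step 4 | 3-[3-bromo-5-methoxy-4-(methoxymethoxy)phenyl]propan-1-ol | COCOc1c(Br)cc(CCCO)cc1OC
F4 | step 4 | {3-[3-bromo-5-methoxy-4-(methoxymethoxy)phenyl]propoxy}triisopropylsilane | COCOc1c(Br)cc(CCCO[Si](C(C)C)(C(C)C)C(C)C)cc1OC
F0 | step 10 | none | none
F5 | step 6 | {[3-(3-fluoro-5-methoxyphenyl)prop-2-yn-1-yl]oxy}triisopropylsilane | COc1cc(F)cc(C#CCO[Si](C(C)C)(C(C)C)C(C)C)c1
F6 | step 11 | dimethyl 3,3'-(6,6'-dihydroxy-5,5'-dimethoxybiphenyl-3,3'-diyl)dipropanoate | COC(=O)CCc1cc(OC)c(O)c(-c2cc(CCC(=O)OC)cc(OC)c2O)c1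
A1 | alternative 1 | diisopropylsilylene-bridged dimethyl ester of the target (dibenzo[d,f][1,3,2]dioxasilepine) | COC(=O)CCc1cc(OC)c2O[Si](C(C)C)(C(C)C)Oc3c(OC)cc(CCC(=O)OC)cc3-c2c1
A2 | alternative 1 | diisopropylsilylene-tethered 4-methoxy-6-(3-methoxy-3-oxopropyl)-2-oxo-2H-pyran-3-yl / 2-ethynyl-6-methoxy-4-(3-methoxy-3-oxopropyl)phenyl bis(ether) | O=C1OC(CCC(=O)OC)=CC(OC)=C1O[Si](C(C)C)(C(C)C)Oc1c(OC)cc(CCC(=O)OC)cc1C#C
A3 | alternative 2 | ring-A benzyl ether of the target dimethyl ester | COC(=O)CCc1cc(OC)c(O)c(-c2cc(CCC(=O)OC)cc(OC)c2OCc2ccccc2)c1
A4 | alternative 2 | methyl 3-[4-(benzyloxy)-3-methoxy-5-(3-methoxy-2-oxopropyl)phenyl]propanoate | COCC(=O)Cc1cc(CCC(=O)OC)cc(OC)c1OCc1ccccc1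
A5 | alternative 2 | methyl 4-formyl-5-oxopentanoate | COC(=O)CCC(C=O)C=O
A6 | alternative 3 | (E,E)-5,5'-dehydrodiferulic acid | COc1cc(/C=C/C(=O)O)cc(-c2cc(/C=C/C(=O)O)cc(OC)c2O)c1O
A7 | alternative 3 | 5,5'-dehydrodivanillin | COc1cc(C=O)cc(-c2cc(C=O)cc(OC)c2O)c1O
A8 | alternative 3 | vanillin | COc1cc(C=O)ccc1O
A9 | alternative 3 | malonic acid | OC(=O)CC(=O)O
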